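**Plan**

1. Core numbering (bicyclo[3.3.1]nonane): C1 = prenyl bridgehead, C2–C3–C4 = keto-enol bridge (C3 carries the aroyl group), C5 = geranyl bridgehead, C6 = CH2, C7 = CH(prenyl), C8 = CMe2, C9 = bridging ketone.
2. Retrosynthesis cuts, in this order: C3–aroyl, C5–geranyl, the C7 prenyl C=C, then both rings at once through C5–C9 and C7–C8, then C2–C3 of the open chain and the C1–prenyl bond of a malonate.
3. Forward: an open-chain, C1-quaternary keto ester closes first to the cyclohexenedione ring C1–C2–C3–C4–C5–C9 (Claisen, bond C5–C9) and then, in the same flask, to the carbocycle C1–C8–C7–C6–C5–C9 (radical, bond C7–C8).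
4. What makes this possible: C9 is a non-enolisable ester carbon on quaternary C1 and the vinylogously acidic C5–H2 can reach it through a six-membered transition state; once that ring exists, the C1 isopropenyl carbon (C8) and the C5 side chain sit 1,3-syn on a flat ring, so a tertiary C8 radical reaches the enal β-carbon C7 in a 6-exo mode.
5. Stereochemistry: C1 from enzymatic desymmetrisation of an achiral malonate; C5 is forced by the bridge (it can epimerise before closure); C7 from the chair-like radical transition state (side arm equatorial, exo).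
6. End game: Wittig reaction for the C7 prenyl group, bridgehead geranylation at C5, aroylation at C3, one global deprotection.

Key step: step 6

Assumption: pig liver esterase hydrolyses the enantiotopic ester group of 3 that leads to (R)-4; if it prefers the other ester, the fallback given for step 2 supplies (R)-4.
Remark: the isopropenyl/prenyl pair on C1 is a 1,5-diene, so every operation up to step 6 is kept at or below 60 °C to exclude a Cope rearrangement; the target is written as its 4-hydroxy-2-oxo enol tautomer.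

**Route**

Step 1
Reactants: 1 dimethyl 2-(propan-2-ylidene)propanedioate; 2 1-bromo-3-methylbut-2-ene
Product: 3 dimethyl 2-(3-methylbut-2-en-1-yl)-2-(prop-1-en-2-yl)propanedioate
Conditions: NaH, THF–DMF, 0 → 23 °C
Reagents that add atoms: none
Why: γ-Deprotonation of the alkylidene malonate gives a dienolate that the primary allylic bromide alkylates at the α-carbon (deconjugative α-alkylation, SN2), which should create quaternary C1 with its isopropenyl group; no stereocenter arises because the two esters are identical.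

Step 2
Reactants: 3 dimethyl 2-(3-methylbut-2-en-1-yl)-2-(prop-1-en-2-yl)propanedioate
Product: 4 (2R)-2-(methoxycarbonyl)-5-methyl-2-(prop-1-en-2-yl)hex-4-enoic acid
Conditions: pig liver esterase, pH 7.5 phosphate buffer–DMSO (9:1), 25 °C
Reagents that add atoms: water, O
Why: Enzymatic desymmetrisation (esterase hydrolysis of one enantiotopic ester of an α,α-disubstituted malonate) should set the C1 stereocenter, the enzyme pocket telling the isopropenyl from the prenyl group; the freed acid becomes C2 and the remaining ester becomes C9.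

Step 3
Reactants: 5 hex-5-en-2-one; 6 3,3-dimethoxyprop-1-ene
Product: 7 (5E)-7,7-dimethoxyhept-5-en-2-one
Conditions: second-generation Grubbs catalyst RuCl2(=CHPh)(PCy3)(H2IMes) (5 mol %), CH2Cl2, 40 °C
Reagents that add atoms: none
Why: Olefin cross-metathesis of a terminal alkene with an allylic acetal should give the thermodynamically favoured E alkene and delivers the C3–C7 chain with the enal masked against base.

Step 4
Reactants: 4 (2R)-2-(methoxycarbonyl)-5-methyl-2-(prop-1-en-2-yl)hex-4-enoic acid; 7 (5E)-7,7-dimethoxyhept-5-en-2-one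
Product: 9 methyl (2R,8E)-10,10-dimethoxy-2-(3-methylbut-2-en-1-yl)-3,5-dioxo-2-(prop-1-en-2-yl)dec-8-enoate, via acyl imidazole 8 (not isolated)
Conditions: 4, CDI, THF, 23 °C; 7, LiN(SiMe3)2 (2.2 equiv), THF, −78 °C; combine, −78 → 0 °C; AcOH
Reagents that add atoms: none
Why: The kinetic methyl-side lithium enolate of 7 should be C-acylated by the acyl imidazole much faster than by the hindered methyl ester (crossed Claisen acylation), which forms C2–C3 without touching C1, the excess base holding the product as its diketonate.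

Step 5
Reactants: 9 methyl (2R,8E)-10,10-dimethoxy-2-(3-methylbut-2-en-1-yl)-3,5-dioxo-2-(prop-1-en-2-yl)dec-8-enoate
Product: 10 methyl (2R,4E,8E)-5,10,10-trimethoxy-2-(3-methylbut-2-en-1-yl)-3-oxo-2-(prop-1-en-2-yl)deca-4,8-dienoate
Conditions: HC(OMe)3, CSA (cat.), MeOH, 23 °C
Reagents that add atoms: trimethyl orthoformate, COC(OC)OC
Why: Acid-catalysed enol etherification of a β-diketone (ketalisation then loss of methanol) should occur at the C4 carbonyl, far less hindered than C2 next to the quaternary centre, giving the conjugated E enol ether; the methoxy group on C4 later keeps C5 from becoming part of an enolised 1,3-diketone.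

Step 6
Reactants: 10 methyl (2R,4E,8E)-5,10,10-trimethoxy-2-(3-methylbut-2-en-1-yl)-3-oxo-2-(prop-1-en-2-yl)deca-4,8-dienoate
Product: 13 2-[(1R,5S,7S)-4-methoxy-8,8-dimethyl-1-(3-methylbut-2-en-1-yl)-2,9-dioxobicyclo[3.3.1]non-3-en-7-yl]acetaldehyde, via monocyclic acetal 11 (not isolated), via monocyclic enal 12 (not isolated)
Conditions: LiN(i-Pr)2 (2.1 equiv), THF, −78 → 0 °C; then AcOH–H2O, 23 °C; then Fe(acac)3 (0.3 equiv), PhSiH3, EtOH, 60 °C (one flask)
Reagents that add atoms: water, O
Why: LiN(i-Pr)2 removes a γ-hydrogen at C5 of the vinylogous ester (the α′ side is the quaternary C1) and the dienolate acylates itself at C5 on the C9 ester (Dieckmann-type Claisen condensation, 6-(enolendo)-exo-trig) to close ring C1–C2–C3–C4–C5–C9, the acidic C5–H of the product driving the equilibrium, after which aqueous AcOH frees the enal. Fe(acac)3/PhSiH3 then transfers a hydrogen atom to the CH2 terminus of the isopropenyl group and the tertiary C8 radical adds 6-exo-trig to the enal β-carbon C7, closing ring C1–C8–C7–C6–C5–C9, the α-formyl radical being reduced and protonated by the medium. The closest known reaction types are the intramolecular Claisen condensation of 3-alkoxy-enone γ-anions and the hydrogen-atom-transfer Giese cyclisation (reductive olefin coupling). C1 is untouched; C5 is fixed by the bridge, since only the epimer with the C6 arm syn to C8 can close and the two epimers interconvert through the C9 enol; C7 is set by a chair-like transition state with the CH=CH–CHO arm equatorial, which should give the exo isomer (7S in 13). The step needs γ-deprotonation only (secured by the blocked α′ position), hydrogen-atom transfer to the 1,1-disubstituted alkene and not to the trisubstituted prenyl alkene (secured by the more accessible terminal CH2 and a limited amount of silane), and ring closure faster than 1,2-acyl shift of the β-keto radical (secured by the activated acceptor held 1,3-syn).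

Step 7
Reactants: 13 2-[(1R,5S,7S)-4-methoxy-8,8-dimethyl-1-(3-methylbut-2-en-1-yl)-2,9-dioxobicyclo[3.3.1]non-3-en-7-yl]acetaldehyde
Product: 14 (1R,5S,7R)-4-methoxy-8,8-dimethyl-1,7-bis(3-methylbut-2-en-1-yl)bicyclo[3.3.1]non-3-ene-2,9-dione
Conditions: i-PrPPh3I, n-BuLi, THF, 0 °C; then 13, −78 → 23 °C
Reagents that add atoms: isopropyltriphenylphosphonium iodide, CC(C)[P+](c1ccccc1)(c1ccccc1)c1ccccc1.[I-]
Why: Wittig olefination of the aldehyde with the non-stabilised isopropylidene ylide should turn the CH2CHO arm into the prenyl group while the hindered C9 ketone and the vinylogous ester stay inert; the C7 descriptor changes from S to R only through the priority rules.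

Step 8
Reactants: 14 (1R,5S,7R)-4-methoxy-8,8-dimethyl-1,7-bis(3-methylbut-2-en-1-yl)bicyclo[3.3.1]non-3-ene-2,9-dione; 15 (2E)-1-bromo-3,7-dimethylocta-2,6-diene
Product: 16 (1R,5S,7R)-5-[(2E)-3,7-dimethylocta-2,6-dien-1-yl]-4-methoxy-8,8-dimethyl-1,7-bis(3-methylbut-2-en-1-yl)bicyclo[3.3.1]non-3-ene-2,9-dione
Conditions: LiN(i-Pr)2, THF, −78 °C; then 15, −78 → 0 °C
Reagents that add atoms: none
Why: Bridgehead lithiation of the bicyclo[3.3.1]nonane-trione enol ether at C5 (the only bridgehead C–H, acidified by the C9 ketone and assisted by the neighbouring methoxy group) followed by SN2 alkylation with the primary allylic bromide should install the geranyl group, the bridgehead geometry allowing retention only.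

Step 9
Reactants: 17 3,4-dihydroxybenzoic acid
Product: 19 3,4-bis[(tert-butyldimethylsilyl)oxy]benzoic acid, via silyl ester 18 (not isolated)
Conditions: TBSCl, imidazole, DMF, 23 °C; then AcOH–H2O–THF, 23 °C
Reagents that add atoms: tert-butyldimethylsilyl chloride, CC(C)(C)[Si](C)(C)Cl
Why: Exhaustive silylation followed by selective hydrolysis of the labile silyl ester should protect both phenols as silyl ethers (silyl ether formation).

Step 10
Reactants: 19 3,4-bis[(tert-butyldimethylsilyl)oxy]benzoic acid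
Product: 20 3,4-bis[(tert-butyldimethylsilyl)oxy]benzoyl chloride
Conditions: (COCl)2, DMF (cat.), CH2Cl2, 0 → 23 °C
Reagents that add atoms: oxalyl chloride, O=C(Cl)C(Cl)=O
Why: Acid chloride formation with oxalyl chloride under Vilsmeier catalysis should leave the aryl silyl ethers intact.

Step 11
Reactants: 16 (1R,5S,7R)-5-[(2E)-3,7-dimethylocta-2,6-dien-1-yl]-4-methoxy-8,8-dimethyl-1,7-bis(3-methylbut-2-en-1-yl)bicyclo[3.3.1]non-3-ene-2,9-dione; 20 3,4-bis[(tert-butyldimethylsilyl)oxy]benzoyl chloride
Product: 21 (1S,5S,7R)-3-{3,4-bis[(tert-butyldimethylsilyl)oxy]benzoyl}-5-[(2E)-3,7-dimethylocta-2,6-dien-1-yl]-4-methoxy-8,8-dimethyl-1,7-bis(3-methylbut-2-en-1-yl)bicyclo[3.3.1]non-3-ene-2,9-dione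
Conditions: lithium 2,2,6,6-tetramethylpiperidide, THF, −78 °C; then 20, −78 → −20 °C
Reagents that add atoms: none
Why: The hindered amide base should remove the vinylic C3–H between the carbonyl and the methoxy carbon (α-lithiation of a β-alkoxy enone) and the vinyllithium is C-acylated by the aroyl chloride (nucleophilic acyl substitution); the C1 descriptor changes from R to S only through the priority rules.

Step 12
Reactants: 21 (1S,5S,7R)-3-{3,4-bis[(tert-butyldimethylsilyl)oxy]benzoyl}-5-[(2E)-3,7-dimethylocta-2,6-dien-1-yl]-4-methoxy-8,8-dimethyl-1,7-bis(3-methylbut-2-en-1-yl)bicyclo[3.3.1]non-3-ene-2,9-dione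
Product: 22 (1S,5S,7R)-3-(3,4-dihydroxybenzoyl)-5-[(2E)-3,7-dimethylocta-2,6-dien-1-yl]-4-hydroxy-8,8-dimethyl-1,7-bis(3-methylbut-2-en-1-yl)bicyclo[3.3.1]non-3-ene-2,9-dione
Conditions: LiOH, 1,4-dioxane–H2O, 90 °C, argon; then aq. HCl
Reagents that add atoms: lithium hydroxide, [Li+].[OH-]
Why: Hydroxide should cleave the vinylogous methyl ester by addition–elimination at C4 and remove both aryl silyl ethers (ester and silyl ether hydrolysis), freeing the enolised triketone and the catechol; the bridgeheads and C7 cannot enolise, so no stereocenter is at risk.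

**Compound list**

1 | dimethyl 2-(propan-2-ylidene)propanedioate | COC(=O)C(=C(C)C)C(=O)OC | starting material
2 | 1-bromo-3-methylbut-2-ene (prenyl bromide) | CC(C)=CCBr | starting material
3 | dimethyl 2-(3-methylbut-2-en-1-yl)-2-(prop-1-en-2-yl)propanedioate | COC(=O)C(CC=C(C)C)(C(C)=C)C(=O)OC | intermediate
4 | (2R)-2-(methoxycarbonyl)-5-methyl-2-(prop-1-en-2-yl)hex-4-enoic acid | CC(=C)[C@](CC=C(C)C)(C(=O)O)C(=O)OC | intermediate
5 | hex-5-en-2-one | CC(=O)CCC=C | starting material
6 | 3,3-dimethoxyprop-1-ene | C=CC(OC)OC | starting material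
7 | (5E)-7,7-dimethoxyhept-5-en-2-one | CC(=O)CC/C=C/C(OC)OC | intermediate
8 | methyl (2R)-2-(1H-imidazole-1-carbonyl)-5-methyl-2-(prop-1-en-2-yl)hex-4-enoate | CC(=C)[C@](CC=C(C)C)(C(=O)n1ccnc1)C(=O)OC | intermediate
9 | methyl (2R,8E)-10,10-dimethoxy-2-(3-methylbut-2-en-1-yl)-3,5-dioxo-2-(prop-1-en-2-yl)dec-8-enoate | CC(=C)[C@](CC=C(C)C)(C(=O)CC(=O)CC/C=C/C(OC)OC)C(=O)OC | intermediate
10 | methyl (2R,4E,8E)-5,10,10-trimethoxy-2-(3-methylbut-2-en-1-yl)-3-oxo-2-(prop-1-en-2-yl)deca-4,8-dienoate | CC(=C)[C@](CC=C(C)C)(C(=O)/C=C(OC)\CC/C=C/C(OC)OC)C(=O)OC | intermediate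
11 | (2R)-6-[(3E)-5,5-dimethoxypent-3-en-1-yl]-5-methoxy-2-(3-methylbut-2-en-1-yl)-2-(prop-1-en-2-yl)cyclohex-4-ene-1,3-dione (both C6 epimers) | CC(=C)[C@]1(CC=C(C)C)C(=O)C=C(OC)C(CC/C=C/C(OC)OC)C1=O | intermediate
12 | (2E)-5-[(5R)-2-methoxy-5-(3-methylbut-2-en-1-yl)-4,6-dioxo-5-(prop-1-en-2-yl)cyclohex-2-en-1-yl]pent-2-enal (both epimers at ring C1) | CC(=C)[C@]1(CC=C(C)C)C(=O)C=C(OC)C(CC/C=C/C=O)C1=O | intermediate
13 | 2-[(1R,5S,7S)-4-methoxy-8,8-dimethyl-1-(3-methylbut-2-en-1-yl)-2,9-dioxobicyclo[3.3.1]non-3-en-7-yl]acetaldehyde | [C@H]12C[C@@H](CC=O)C(C)(C)[C@](CC=C(C)C)(C(=O)C=C1OC)C2=O | intermediate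
14 | (1R,5S,7R)-4-methoxy-8,8-dimethyl-1,7-bis(3-methylbut-2-en-1-yl)bicyclo[3.3.1]non-3-ene-2,9-dione | [C@H]12C[C@@H](CC=C(C)C)C(C)(C)[C@](CC=C(C)C)(C(=O)C=C1OC)C2=O | intermediate
15 | (2E)-1-bromo-3,7-dimethylocta-2,6-diene (geranyl bromide) | CC(C)=CCC/C(C)=C/CBr | starting material
16 | (1R,5S,7R)-5-[(2E)-3,7-dimethylocta-2,6-dien-1-yl]-4-methoxy-8,8-dimethyl-1,7-bis(3-methylbut-2-en-1-yl)bicyclo[3.3.1]non-3-ene-2,9-dione | CC(C)=CCC/C(C)=C/C[C@]12C[C@@H](CC=C(C)C)C(C)(C)[C@](CC=C(C)C)(C(=O)C=C1OC)C2=O | intermediate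
17 | 3,4-dihydroxybenzoic acid | OC(=O)c1ccc(O)c(O)c1 | starting material
18 | tert-butyldimethylsilyl 3,4-bis[(tert-butyldimethylsilyl)oxy]benzoate | CC(C)(C)[Si](C)(C)OC(=O)c1ccc(O[Si](C)(C)C(C)(C)C)c(O[Si](C)(C)C(C)(C)C)c1 | intermediate
19 | 3,4-bis[(tert-butyldimethylsilyl)oxy]benzoic acid | OC(=O)c1ccc(O[Si](C)(C)C(C)(C)C)c(O[Si](C)(C)C(C)(C)C)c1 | intermediate
20 | 3,4-bis[(tert-butyldimethylsilyl)oxy]benzoyl chloride | ClC(=O)c1ccc(O[Si](C)(C)C(C)(C)C)c(O[Si](C)(C)C(C)(C)C)c1 | intermediate
21 | (1S,5S,7R)-3-{3,4-bis[(tert-butyldimethylsilyl)oxy]benzoyl}-5-[(2E)-3,7-dimethylocta-2,6-dien-1-yl]-4-methoxy-8,8-dimethyl-1,7-bis(3-methylbut-2-en-1-yl)bicyclo[3.3.1]non-3-ene-2,9-dione | CC(C)=CCC/C(C)=C/C[C@]12C[C@@H](CC=C(C)C)C(C)(C)[C@](CC=C(C)C)(C(=O)C(C(=O)c3ccc(O[Si](C)(C)C(C)(C)C)c(O[Si](C)(C)C(C)(C)C)c3)=C1OC)C2=O | intermediate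
22 | (1S,5S,7R)-3-(3,4-dihydroxybenzoyl)-5-[(2E)-3,7-dimethylocta-2,6-dien-1-yl]-4-hydroxy-8,8-dimethyl-1,7-bis(3-methylbut-2-en-1-yl)bicyclo[3.3.1]non-3-ene-2,9-dione | CC(C)=CCC/C(C)=C/C[C@]12C[C@@H](CC=C(C)C)C(C)(C)[C@](CC=C(C)C)(C(=O)C(C(=O)c3ccc(O)c(O)c3)=C1O)C2=O | target

**Step count**

Total steps: 12. Longest linear sequence: 9 (steps 1, 2, 4, 5, 6, 7, 8, 11, 12).

**Steps most likely to fail**

Step 6. Hydrogen-atom transfer may also take place at the trisubstituted prenyl alkene; the β-keto tertiary radical may undergo 1,2-acyl migration before it closes the ring; C5 may remain enolised and flat, so that the side arm cannot reach C8; and the enol ether may be lost during the acid stage. The fallback builds the same bicyclic core by other bonds, using known chemistry, and sets out from 2 together with commercial 3-methoxycyclohex-2-en-1-one. α′-Alkylation (LiN(i-Pr)2, THF, −78 °C, then 2) should give 3-methoxy-6-(3-methylbut-2-en-1-yl)cyclohex-2-en-1-one F1. Addition of MeLi and acid hydrolysis (Stork–Danheiser transposition) should give 3-methyl-4-(3-methylbut-2-en-1-yl)cyclohex-2-en-1-one F2. Conjugate addition of Me2CuLi with trapping of the enolate by 2, then equilibration, should give racemic cis-3,3-dimethyl-2,4-bis(3-methylbut-2-en-1-yl)cyclohexan-1-one F3. Ketalisation–elimination (HC(OMe)3, TsOH) should give racemic cis-1-methoxy-5,5-dimethyl-4,6-bis(3-methylbut-2-en-1-yl)cyclohex-1-ene F4. Effenberger cyclisation with malonyl dichloride followed by aqueous KOH should give racemic 8,8-dimethyl-1,7-bis(3-methylbut-2-en-1-yl)bicyclo[3.3.1]nonane-2,4,9-trione F5. O-Methylation (Me2SO4, K2CO3, acetone) and separation of the regioisomer should give racemic 14 F6, which is resolved by preparative chiral-phase HPLC and rejoins the route at 14.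

Step 2. The esterase may distinguish the two bulky alkenyl groups poorly, or prefer the other enantiotopic ester. The fallback sets out from 3: unselective mono-saponification (KOH, 1 equiv, MeOH–H2O) should give racemic 2-(methoxycarbonyl)-5-methyl-2-(prop-1-en-2-yl)hex-4-enoic acid F7. Classical resolution by fractional crystallisation of its salt with 1-phenylethylamine (whichever enantiomer gives the less soluble salt of the R acid) should give 1-phenylethylammonium (2R)-2-(methoxycarbonyl)-5-methyl-2-(prop-1-en-2-yl)hex-4-enoate F8. Acidification returns the route at 4.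

Step 8. Deprotonation of the bridgehead next to the methoxy-bearing C4 may be slow and lose out to removal of the vinylic C3–H, which would lead to alkylation at C3 or on oxygen. The fallback sets out from 14 and moves the enol ether so that C5–H is α to a carbonyl. LiOH (1,4-dioxane–H2O, 90 °C) should give (1R,5S,7R)-8,8-dimethyl-1,7-bis(3-methylbut-2-en-1-yl)bicyclo[3.3.1]nonane-2,4,9-trione F9. O-Methylation (Me2SO4, K2CO3, acetone) and separation from re-formed 14 should give the regioisomer of 14 with methoxy on C2 and the carbonyl on C4 F10. Bridgehead lithiation and geranylation (LiN(i-Pr)2, then 15) should give the corresponding regioisomer of 16 F11. C3 aroylation with 20 under the conditions of step 11 should give the corresponding regioisomer of 21 F12, and LiOH under the conditions of step 12 then gives 22 directly.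

**Further compounds**

F1 | step 6 | 3-methoxy-6-(3-methylbut-2-en-1-yl)cyclohex-2-en-1-one (racemic) | COC1=CC(=O)C(CC=C(C)C)CC1
F2 | step 6 | 3-methyl-4-(3-methylbut-2-en-1-yl)cyclohex-2-en-1-one (racemic) | CC1=CC(=O)CCC1CC=C(C)C
F3 | step 6 | racemic cis-3,3-dimethyl-2,4-bis(3-methylbut-2-en-1-yl)cyclohexan-1-one | O=C1CC[C@@H](CC=C(C)C)C(C)(C)[C@H]1CC=C(C)C
F4 | step 6 | racemic cis-1-methoxy-5,5-dimethyl-4,6-bis(3-methylbut-2-en-1-yl)cyclohex-1-ene | COC1=CC[C@@H](CC=C(C)C)C(C)(C)[C@H]1CC=C(C)C
F5 | step 6 | racemic 8,8-dimethyl-1,7-bis(3-methylbut-2-en-1-yl)bicyclo[3.3.1]nonane-2,4,9-trione (relative configuration of 14) | [C@H]12C[C@@H](CC=C(C)C)C(C)(C)[C@](CC=C(C)C)(C(=O)CC1=O)C2=O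
F6 | step 6 | racemic 4-methoxy-8,8-dimethyl-1,7-bis(3-methylbut-2-en-1-yl)bicyclo[3.3.1]non-3-ene-2,9-dione (racemate of 14) | [C@H]12C[C@@H](CC=C(C)C)C(C)(C)[C@](CC=C(C)C)(C(=O)C=C1OC)C2=O
F7 | step 2 | racemic 2-(methoxycarbonyl)-5-methyl-2-(prop-1-en-2-yl)hex-4-enoic acid | CC(=C)C(CC=C(C)C)(C(=O)O)C(=O)OC
F8 | step 2 | 1-phenylethylammonium (2R)-2-(methoxycarbonyl)-5-methyl-2-(prop-1-en-2-yl)hex-4-enoate (one enantiomer of the amine, drawn without its configuration) | CC(=C)[C@](CC=C(C)C)(C(=O)[O-])C(=O)OC.CC([NH3+])c1ccccc1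
F9 | step 8 | (1R,5S,7R)-8,8-dimethyl-1,7-bis(3-methylbut-2-en-1-yl)bicyclo[3.3.1]nonane-2,4,9-trione | [C@H]12C[C@@H](CC=C(C)C)C(C)(C)[C@](CC=C(C)C)(C(=O)CC1=O)C2=O
F10 | step 8 | regioisomer of 14 with methoxy on C2 and carbonyl on C4 (configuration of 14) | [C@H]12C[C@@H](CC=C(C)C)C(C)(C)[C@](CC=C(C)C)(C(OC)=CC1=O)C2=O
F11 | step 8 | regioisomer of 16 with methoxy on C2 and carbonyl on C4 (configuration of 16) | CC(C)=CCC/C(C)=C/C[C@]12C[C@@H](CC=C(C)C)C(C)(C)[C@](CC=C(C)C)(C(OC)=CC1=O)C2=O
F12 | step 8 | regioisomer of 21 with methoxy on C2 and carbonyl on C4 (configuration of 21) | CC(C)=CCC/C(C)=C/C[C@]12C[C@@H](CC=C(C)C)C(C)(C)[C@](CC=C(C)C)(C(OC)=C(C(=O)c3ccc(O[Si](C)(C)C(C)(C)C)c(O[Si](C)(C)C(C)(C)C)c3)C1=O)C2=O
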